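Take the last row of each run before fitting anything.

| setting | grey | green | Tuesday's | Friday's | Wednesday's | Sunday's |
|---|---|---|---|---|---|---|
| substrate | 0.064 M | 0.24 M | 0.23 M | 0.30 M | 0.080 M | 0.15 M |
| remark | run made earlier | run made earlier |  |  |  |  |
| time |  |  | 8.0 min | 8.0 min | 8.0 min | 8.0 min |

| run | time / min | intermediate A / % | target / % | substrate / % |
|---|---|---|---|---|
| grey | 1.00 | 8 | 2 | 77 |
| grey | 2.00 | 18 | 0 | 58 |
| grey | 3.00 | 19 | 0 | 44 |
| grey | 4.00 | 20 | 0 | 37 |
| grey | 5.00 | 18 | 2 | 30 |
| grey | 6.00 | 23 | 4 | 22 |
| green | 0.417 | 5 | 1 | 68 |
| green | 0.667 | 7 | 4 | 60 |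
| green | 1.33 | 6 | 0 | 37 |
| green | 2.00 | 11 | 3 | 26 |
| green | 3.00 | 11 | 0 | 20 |
| green | 6.00 | 14 | 1 | 7 |

(readings scatter by 2 percentage points)

- the flasks put in order of amount of intermediate A, in percent of the substrate charged, best first, at 8.0 min (Tuesday's / Friday's / Wednesday's / Sunday's)
- the amount of intermediate A, in percent of the substrate charged of the flask you put first, at 8.0 min
- the amount of intermediate A, in percent of the substrate charged of the flask you put last, at 8.0 min

Read the intermediate A column first. In the grey run it stands at 20%, 18% and 23% over the last three readings. In the green run it goes 11%, 11%, 14% from 2.00 min on, against a scatter of 2 percentage points per reading. So we treat intermediate A as flat in time at this stage, and we carry the 6.00 min readings over to 8.0 min.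

Now read the last rows against each other, which stand at the same time. The green run reads more substrate used than the grey run, yet it reads less intermediate A. Loading, then, is the setting we follow.

We define the dilution exponent n, the steepness with which the logarithm of the percentage of intermediate A falls against the logarithm of the charged substrate, taken between the two last rows: n = 0.376. It rests on two readings, so it carries their scatter.

Scaling the grey reading by n, we commit to 21.2% for Wednesday's, 16.7% for Sunday's, 14.2% for Tuesday's and 12.9% for Friday's. The last two lie 1.3 points apart against a scatter of 2 points per reading, so the order of that pair rests on the rule.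

The forecast gives Wednesday's > Sunday's > Tuesday's > Friday's, with 22% and 13%, and says “Dilute flasks win”.

The flasks give Wednesday's > Sunday's > Tuesday's > Friday's, with 21.2% for Wednesday's and 10.8% for Friday's.

    intermediate B → target (k = 0.00174 s⁻¹)
    2 substrate → self-condensation product (k = 0.0327 M⁻¹ s⁻¹)
    intermediate A → intermediate B (k = 0.00170 s⁻¹)
    substrate → intermediate A (k = 0.00188 s⁻¹)

At 8.00 min, Friday's holds 75.4% of its charged substrate as self-condensation product, more than the 49.6% in Wednesday's. Between these two flasks the same exponent comes out at 0.510, steeper than n. Carried to a neighbour of Wednesday's charged with 0.032 M, n gives 29.8%, and that flask holds 28.4% of intermediate A at 8.00 min.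

The earlier runs and the new flask are simulated on assumed constants; the scatter is artificial.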